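**Retrosynthetic overview**

- Target: (2S)-2-(2,5-dihydroxyphenyl)-5-hydroxy-7-methoxy-8-[(2R)-lavandulyl]chroman-4-one (side chain numbered C1″–C6″, C1″ on C8). The last disconnection is an acidic global deprotection of a tris-MOM ether whose C4 ketone is carried as a TIPS enol ether.
- Side chain: the prenyl arm comes from a Zweifel olefination, after a Matteson CH2 insertion, of an α-chiral allylic boronic ester. That ester is made together with the C8–C1″ bond in one three-component conjunctive coupling of the 8-bromo enol ether, vinyl-B(pin) and isopropenylmagnesium bromide.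
- Enabling feature: C8 of ring A (between O1 and the C7–OMe carbon) carries a CH2–CH unit whose CH (C2″) bears an alkenyl group (isopropenyl). This is an aryl–vinyl–alkenyl array, with boron left on C2″ where the prenyl CH2 will stand. C8 is also the only carbon ortho to the free phenol of the acetophenone, so bromine goes there.
- Ring order: ring A is bought (phloroacetophenone ether); ring C is closed as a chromone through the phenol next to bromine; ring B is attached by rhodium-catalysed asymmetric 1,4-addition, which sets C2; the side chain is built last.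

Key step: step 8

Remark: the sense of induction of the chiral ligands in steps 6 and 8 is assigned by analogy with the parent reactions; if a first run shows the opposite configuration, the antipodal ligand is used.

**Route**

Step 1
Reactants: 1 2′,6′-dihydroxy-4′-methoxyacetophenone
Product: 2 1-[2-hydroxy-4-methoxy-6-(methoxymethoxy)phenyl]ethanone
Conditions: MOMCl (1.05 equiv), i-Pr2NEt, CH2Cl2, 0 °C to rt
Reagents that add atoms: chloromethyl methyl ether (MOMCl), COCCl
Why: O-alkylation (MOM protection) of one of two equivalent phenols should stop at the mono-ether because the remaining OH is locked in the hydrogen bond to the acetyl carbonyl.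

Step 2
Reactants: 2 1-[2-hydroxy-4-methoxy-6-(methoxymethoxy)phenyl]ethanone
Product: 3 1-[3-bromo-2-hydroxy-4-methoxy-6-(methoxymethoxy)phenyl]ethanone
Conditions: NBS (1.0 equiv), i-Pr2NH (10 mol%), CH2Cl2, 0 °C
Reagents that add atoms: N-bromosuccinimide, O=C1CCC(=O)N1Br
Why: Electrophilic aromatic bromination under the amine-mediated, ortho-directing NBS protocol should go to C3, the only position ortho to the free phenol, which fixes the halogen at the future C8.

Step 3
Reactants: 3 1-[3-bromo-2-hydroxy-4-methoxy-6-(methoxymethoxy)phenyl]ethanone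
Product: 5 8-bromo-7-methoxy-5-(methoxymethoxy)-4H-chromen-4-one, via enaminone 4 (not isolated)
Conditions: Me2NCH(OMe)2, toluene, 100 °C; then AcOH, 60 °C
Reagents that add atoms: N,N-dimethylformamide dimethyl acetal, COC(OC)N(C)C
Why: Enaminone formation at the acetyl methyl group, then acid-promoted 6-endo addition of the only free phenol and loss of dimethylamine (the DMF-DMA chromone synthesis), closes ring C on the oxygen next to bromine.

Step 4
Reactants: 6 hydroquinone
Product: 7 1,4-bis(methoxymethoxy)benzene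
Conditions: MOMCl (2.5 equiv), i-Pr2NEt, CH2Cl2, 0 °C to reflux
Reagents that add atoms: chloromethyl methyl ether (MOMCl), COCCl
Why: Twofold O-alkylation (MOM protection) of an unhindered diphenol is routine and gives the directing groups for the next step.

Step 5
Reactants: 7 1,4-bis(methoxymethoxy)benzene
Product: 10 [2,5-bis(methoxymethoxy)phenyl]boronic acid, via aryllithium 8 (not isolated), via dimethyl boronate 9 (not isolated)
Conditions: n-BuLi, THF, 0 °C; B(OMe)3, −78 °C to rt; H2O
Reagents that add atoms: trimethyl borate, COB(OC)OC; water, O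
Why: Directed ortho-metalation by a MOM ether (all four ring positions of 7 are equivalent) and borylation of the aryllithium, hydrolysed on work-up, should give a single boronic acid.

Step 6
Reactants: 5 8-bromo-7-methoxy-5-(methoxymethoxy)-4H-chromen-4-one; 10 [2,5-bis(methoxymethoxy)phenyl]boronic acid
Product: 11 (2S)-8-bromo-2-[2,5-bis(methoxymethoxy)phenyl]-7-methoxy-5-(methoxymethoxy)-2,3-dihydro-4H-chromen-4-one
Conditions: [Rh(OH)(cod)]2 (3 mol%), MeO-F12-BIPHEP (antipode giving 2S, 7 mol%), 10 (3 equiv), toluene–H2O, 40 °C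
Reagents that add atoms: none
Why: Rhodium-catalysed asymmetric 1,4-addition of an arylboronic acid to a chromone (Hayashi–Miyaura type, established for 5,7-dioxygenated flavanones) should set C2 through face selection by the chiral bisphosphine, under neutral conditions that do not reopen ring C and leave the aryl bromide untouched.

Step 7
Reactants: 11 (2S)-8-bromo-2-[2,5-bis(methoxymethoxy)phenyl]-7-methoxy-5-(methoxymethoxy)-2,3-dihydro-4H-chromen-4-one
Product: 12 (2S)-8-bromo-2-[2,5-bis(methoxymethoxy)phenyl]-7-methoxy-5-(methoxymethoxy)-4-[(triisopropylsilyl)oxy]-2H-chromene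
Conditions: TIPSOTf, Et3N, CH2Cl2, 0 °C
Reagents that add atoms: triisopropylsilyl trifluoromethanesulfonate, CC(C)[Si](OS(=O)(=O)C(F)(F)F)(C(C)C)C(C)C
Why: Soft enolisation and O-silylation toward C3, the only enolisable position, masks the C4 ketone as a base-robust silyl enol ether for steps 8–10 without touching C2, whose hydrogen is not acidic under these conditions.

Step 8
Reactants: 12 (2S)-8-bromo-2-[2,5-bis(methoxymethoxy)phenyl]-7-methoxy-5-(methoxymethoxy)-4-[(triisopropylsilyl)oxy]-2H-chromene; 13 vinylboronic acid pinacol ester; 14 isopropenylmagnesium bromide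
Product: 16 (2S)-2-[2,5-bis(methoxymethoxy)phenyl]-7-methoxy-5-(methoxymethoxy)-8-[(2R)-3-methyl-2-(4,4,5,5-tetramethyl-1,3,2-dioxaborolan-2-yl)but-3-en-1-yl]-4-[(triisopropylsilyl)oxy]-2H-chromene, via magnesium borate complex 15 (not isolated)
Conditions: 13, 14, NaOTf, THF, 0 °C to rt; then 12, Pd(OAc)2 (3 mol%), MandyPhos (antipode giving 2″R, 3.6 mol%), THF–DMSO, 60 °C
Reagents that add atoms: none
Why: Oxidative addition of zerovalent palladium into the C8–Br bond gives, after triflate-assisted loss of bromide, a cationic arylpalladium species that binds the unsubstituted vinyl group of borate 15; the isopropenyl group then shifts from boron to the boron-bearing vinyl carbon anti to palladium (1,2-metallate rearrangement), and reductive elimination from the resulting alkyl(aryl)palladium forms the C8–C1″ bond. The closest known reaction type is the enantioselective palladium/MandyPhos conjunctive cross-coupling of bis(alkenyl)borates with aryl electrophiles, which gives α-chiral allylic boronic esters. No ring is closed. The new stereocentre C2″ is set in the metallate shift by the ligand, which selects the enantiotopic face of the vinyl group; C2 is remote, so the ligand antipode should decide the C2″ configuration. The step needs the vinyl group to act as acceptor and the α-branched isopropenyl group to migrate, conjunctive coupling to outrun direct alkenyl transfer to palladium, and a substrate without electrophilic or acidic sites: the different substitution of the two alkenyl groups, the bidentate ligand with halide abstraction, and the silyl enol ether secure these in turn, and C8–Br is the only carbon–halogen bond.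

Step 9
Reactants: 16 (2S)-2-[2,5-bis(methoxymethoxy)phenyl]-7-methoxy-5-(methoxymethoxy)-8-[(2R)-3-methyl-2-(4,4,5,5-tetramethyl-1,3,2-dioxaborolan-2-yl)but-3-en-1-yl]-4-[(triisopropylsilyl)oxy]-2H-chromene
Product: 18 (2S)-2-[2,5-bis(methoxymethoxy)phenyl]-7-methoxy-5-(methoxymethoxy)-8-{(2R)-3-methyl-2-[(4,4,5,5-tetramethyl-1,3,2-dioxaborolan-2-yl)methyl]but-3-en-1-yl}-4-[(triisopropylsilyl)oxy]-2H-chromene, via chloromethyl borate complex 17 (not isolated)
Conditions: BrCH2Cl (2 equiv), n-BuLi (1.8 equiv), THF, −78 °C to rt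
Reagents that add atoms: bromochloromethane, ClCBr
Why: Matteson homologation: chloromethyllithium made in situ adds to boron and the allylic carbon migrates with retention while chloride leaves, so C2″ keeps its configuration and gains the CH2 of the prenyl arm.

Step 10
Reactants: 18 (2S)-2-[2,5-bis(methoxymethoxy)phenyl]-7-methoxy-5-(methoxymethoxy)-8-{(2R)-3-methyl-2-[(4,4,5,5-tetramethyl-1,3,2-dioxaborolan-2-yl)methyl]but-3-en-1-yl}-4-[(triisopropylsilyl)oxy]-2H-chromene
Product: 21 (2S)-2-[2,5-bis(methoxymethoxy)phenyl]-7-methoxy-5-(methoxymethoxy)-8-[(2R)-5-methyl-2-(prop-1-en-2-yl)hex-4-en-1-yl]-4-[(triisopropylsilyl)oxy]-2H-chromene, via alkenyl borate complex 19 (not isolated), via iodo boronic ester 20 (not isolated)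
Conditions: Me2C=CHBr, t-BuLi (2 equiv per bromide), Et2O, −78 °C; add 18, THF, −78 °C; I2 (1.05 equiv), MeOH; NaOMe, −78 to 0 °C
Reagents that add atoms: 1-bromo-2-methylprop-1-ene (as its lithio derivative), CC(C)=CBr
Why: Zweifel olefination: the alkenyllithium forms a borate, iodine triggers 1,2-migration of the primary alkyl group, and methoxide-induced anti-elimination of boron and iodide gives the trisubstituted alkene, which has no geometry to control (two methyl groups on the far carbon) and leaves C2″ untouched, while the TIPS enol ether should survive cold methoxide.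

Step 11
Reactants: 21 (2S)-2-[2,5-bis(methoxymethoxy)phenyl]-7-methoxy-5-(methoxymethoxy)-8-[(2R)-5-methyl-2-(prop-1-en-2-yl)hex-4-en-1-yl]-4-[(triisopropylsilyl)oxy]-2H-chromene
Product: 22 (2S)-2-(2,5-dihydroxyphenyl)-5-hydroxy-7-methoxy-8-[(2R)-5-methyl-2-(prop-1-en-2-yl)hex-4-en-1-yl]-2,3-dihydro-4H-chromen-4-one (CNP0197014.2)
Conditions: 3 M aq. HCl, MeOH–THF, 40 °C
Reagents that add atoms: none
Why: Acid-catalysed acetal cleavage removes the three MOM groups and C3-protonation of the silyl enol ether returns the C4 ketone; acid does not open ring C, so C2 should hold, and the lavandulyl alkenes have no neighbouring phenol to add to them (O1 is in ring C and C7 carries OMe).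

**Compound list**

1 | 2′,6′-dihydroxy-4′-methoxyacetophenone | CC(=O)c1c(O)cc(OC)cc1O | starting material
2 | 1-[2-hydroxy-4-methoxy-6-(methoxymethoxy)phenyl]ethanone | CC(=O)c1c(O)cc(OC)cc1OCOC | intermediate
3 | 1-[3-bromo-2-hydroxy-4-methoxy-6-(methoxymethoxy)phenyl]ethanone | CC(=O)c1c(O)c(Br)c(OC)cc1OCOC | intermediate
4 | (E)-1-[3-bromo-2-hydroxy-4-methoxy-6-(methoxymethoxy)phenyl]-3-(dimethylamino)prop-2-en-1-one (enaminone) | CN(C)/C=C/C(=O)c1c(O)c(Br)c(OC)cc1OCOC | intermediate (not isolated)
5 | 8-bromo-7-methoxy-5-(methoxymethoxy)-4H-chromen-4-one | O=c1ccoc2c(Br)c(OC)cc(OCOC)c12 | intermediate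
6 | hydroquinone | Oc1ccc(O)cc1 | starting material
7 | 1,4-bis(methoxymethoxy)benzene | COCOc1ccc(OCOC)cc1 | intermediate
8 | 2,5-bis(methoxymethoxy)phenyllithium | COCOc1ccc(OCOC)c([Li])c1 | intermediate (not isolated)
9 | dimethyl [2,5-bis(methoxymethoxy)phenyl]boronate | COCOc1ccc(OCOC)c(B(OC)OC)c1 | intermediate (not isolated)
10 | [2,5-bis(methoxymethoxy)phenyl]boronic acid | COCOc1ccc(OCOC)c(B(O)O)c1 | intermediate
11 | (2S)-8-bromo-2-[2,5-bis(methoxymethoxy)phenyl]-7-methoxy-5-(methoxymethoxy)-2,3-dihydro-4H-chromen-4-one | O=C1C[C@@H](c2cc(OCOC)ccc2OCOC)Oc2c(Br)c(OC)cc(OCOC)c12 | intermediate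
12 | (2S)-8-bromo-2-[2,5-bis(methoxymethoxy)phenyl]-7-methoxy-5-(methoxymethoxy)-4-[(triisopropylsilyl)oxy]-2H-chromene | CC(C)[Si](OC1=C[C@@H](c2cc(OCOC)ccc2OCOC)Oc2c(Br)c(OC)cc(OCOC)c12)(C(C)C)C(C)C | intermediate
13 | vinylboronic acid pinacol ester (4,4,5,5-tetramethyl-2-vinyl-1,3,2-dioxaborolane) | C=CB1OC(C)(C)C(C)(C)O1 | starting material
14 | isopropenylmagnesium bromide | CC(=C)[Mg]Br | starting material
15 | bromomagnesium isopropenyl(pinacolato)(vinyl)borate | C=C[B-]1(C(C)=C)OC(C)(C)C(C)(C)O1.[Mg+]Br | intermediate (not isolated)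
16 | (2S)-2-[2,5-bis(methoxymethoxy)phenyl]-7-methoxy-5-(methoxymethoxy)-8-[(2R)-3-methyl-2-(4,4,5,5-tetramethyl-1,3,2-dioxaborolan-2-yl)but-3-en-1-yl]-4-[(triisopropylsilyl)oxy]-2H-chromene | C=C(C)[C@H](B1OC(C)(C)C(C)(C)O1)Cc1c(OC)cc(OCOC)c2c1O[C@H](c1cc(OCOC)ccc1OCOC)C=C2O[Si](C(C)C)(C(C)C)C(C)C | intermediate
17 | lithium chloromethyl borate complex of 16 | C=C(C)[C@H]([B-]1(CCl)OC(C)(C)C(C)(C)O1)Cc1c(OC)cc(OCOC)c2c1O[C@H](c1cc(OCOC)ccc1OCOC)C=C2O[Si](C(C)C)(C(C)C)C(C)C.[Li+] | intermediate (not isolated)
18 | (2S)-2-[2,5-bis(methoxymethoxy)phenyl]-7-methoxy-5-(methoxymethoxy)-8-{(2R)-3-methyl-2-[(4,4,5,5-tetramethyl-1,3,2-dioxaborolan-2-yl)methyl]but-3-en-1-yl}-4-[(triisopropylsilyl)oxy]-2H-chromene | C=C(C)[C@H](CB1OC(C)(C)C(C)(C)O1)Cc1c(OC)cc(OCOC)c2c1O[C@H](c1cc(OCOC)ccc1OCOC)C=C2O[Si](C(C)C)(C(C)C)C(C)C | intermediate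
19 | lithium (2-methylprop-1-enyl) borate complex of 18 | C=C(C)[C@H](C[B-]1(C=C(C)C)OC(C)(C)C(C)(C)O1)Cc1c(OC)cc(OCOC)c2c1O[C@H](c1cc(OCOC)ccc1OCOC)C=C2O[Si](C(C)C)(C(C)C)C(C)C.[Li+] | intermediate (not isolated)
20 | β-iodo boronic ester formed from 19 by iodine-induced 1,2-migration (boron-bearing carbon as a mixture of epimers) | C=C(C)[C@H](CC(B1OC(C)(C)C(C)(C)O1)C(C)(C)I)Cc1c(OC)cc(OCOC)c2c1O[C@H](c1cc(OCOC)ccc1OCOC)C=C2O[Si](C(C)C)(C(C)C)C(C)C | intermediate (not isolated)
21 | (2S)-2-[2,5-bis(methoxymethoxy)phenyl]-7-methoxy-5-(methoxymethoxy)-8-[(2R)-5-methyl-2-(prop-1-en-2-yl)hex-4-en-1-yl]-4-[(triisopropylsilyl)oxy]-2H-chromene | C=C(C)[C@H](CC=C(C)C)Cc1c(OC)cc(OCOC)c2c1O[C@H](c1cc(OCOC)ccc1OCOC)C=C2O[Si](C(C)C)(C(C)C)C(C)C | intermediate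
22 | (2S)-2-(2,5-dihydroxyphenyl)-5-hydroxy-7-methoxy-8-[(2R)-5-methyl-2-(prop-1-en-2-yl)hex-4-en-1-yl]-2,3-dihydro-4H-chromen-4-one | C=C(C)[C@H](CC=C(C)C)Cc1c(OC)cc(O)c2c1O[C@H](c1cc(O)ccc1O)CC2=O | target

**Step count and risks**

Total: 11 steps. Longest linear sequence: 9 steps (steps 1–3 and 6–11); steps 4 and 5 make the boronic acid for step 6.

Most likely to fail:

1. Step 8. Oxidative addition into the electron-rich, doubly ortho-oxygenated C8–Br bond may be slow. Direct alkenyl transfer from the borate to palladium (Suzuki-type coupling) could then take over, and facial selectivity may erode at the temperature needed. Fallback: the side chain is made whole with its stereocentre and attached to 12 by a different coupling. (4S)-4-Benzyloxazolidin-2-one is N-acylated (n-BuLi, 3-methylbut-2-enoyl chloride) to (4S)-4-benzyl-3-(3-methylbut-2-enoyl)oxazolidin-2-one F1. Deconjugative Evans alkylation of its sodium dienolate (NaN(SiMe3)2, prenyl bromide, THF, −78 °C) should give (4S)-4-benzyl-3-[(2S)-5-methyl-2-(prop-1-en-2-yl)hex-4-enoyl]oxazolidin-2-one F2. LiBH4 reduction gives (S)-lavandulol F3, and I2/PPh3/imidazole gives (S)-lavandulyl iodide F4. Iodine–lithium exchange (t-BuLi, Et2O, −78 °C) and capture with B-methoxy-9-BBN gives lithium B-methoxy-B-[(S)-lavandulyl]-9-borabicyclo[3.3.1]nonane borate F5. B-alkyl Suzuki–Miyaura coupling of F5 with 12 (Pd(OAc)2, SPhos, aq. K3PO4, THF–DMF, 50 °C) comes back to the route at 21.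

2. Step 6. Protodeboronation of the ortho-alkoxy boronic acid may outrun transmetalation, the electron-rich chromone is a poor acceptor, and face selection may be incomplete. Fallback: ring C is closed by the chalcone route and the enantiomers are separated. From 3, Claisen–Schmidt condensation (KOH, EtOH, rt) with 2,5-bis(methoxymethoxy)benzaldehyde F6 (from 2,5-dihydroxybenzaldehyde, MOMCl, i-Pr2NEt) gives (E)-1-[3-bromo-2-hydroxy-4-methoxy-6-(methoxymethoxy)phenyl]-3-[2,5-bis(methoxymethoxy)phenyl]prop-2-en-1-one F7. NaOAc in refluxing EtOH closes it by 6-endo oxa-Michael addition to racemic 8-bromo-2-[2,5-bis(methoxymethoxy)phenyl]-7-methoxy-5-(methoxymethoxy)chroman-4-one F8. Preparative HPLC on a chiral stationary phase then delivers 11; the 2R antipode is re-equilibrated with base through F7 and recycled.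

3. Step 10. Iodine may attack the silyl enol ether or C6 of ring A in competition with the borate, and methoxide may strip the silyl group and then open ring C. Fallback: from 18, the prenyl arm is closed without electrophilic iodine or organolithium by B-alkyl Suzuki–Miyaura coupling with 1-bromo-2-methylprop-1-ene (Pd(OAc)2, RuPhos, aq. K3PO4, toluene, 80 °C), which comes back to the route at 21.

**Further compounds**

F1 | step 8 | (4S)-4-benzyl-3-(3-methylbut-2-enoyl)oxazolidin-2-one | CC(C)=CC(=O)N1[C@@H](Cc2ccccc2)COC1=O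
F2 | step 8 | (4S)-4-benzyl-3-[(2S)-5-methyl-2-(prop-1-en-2-yl)hex-4-enoyl]oxazolidin-2-one | C=C(C)[C@H](CC=C(C)C)C(=O)N1[C@@H](Cc2ccccc2)COC1=O
F3 | step 8 | (S)-lavandulol, (2S)-5-methyl-2-(prop-1-en-2-yl)hex-4-en-1-ol | C=C(C)[C@H](CC=C(C)C)CO
F4 | step 8 | (S)-lavandulyl iodide, (2S)-1-iodo-5-methyl-2-(prop-1-en-2-yl)hex-4-ene | C=C(C)[C@H](CC=C(C)C)CI
F5 | step 8 | lithium B-methoxy-B-[(2S)-5-methyl-2-(prop-1-en-2-yl)hex-4-en-1-yl]-9-borabicyclo[3.3.1]nonane borate | C=C(C)[C@H](CC=C(C)C)C[B-]1(OC)C2CCCC1CCC2.[Li+]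
F6 | step 6 | 2,5-bis(methoxymethoxy)benzaldehyde | COCOc1ccc(OCOC)c(C=O)c1
F7 | step 6 | (E)-1-[3-bromo-2-hydroxy-4-methoxy-6-(methoxymethoxy)phenyl]-3-[2,5-bis(methoxymethoxy)phenyl]prop-2-en-1-one | O=C(/C=C/c1cc(OCOC)ccc1OCOC)c1c(O)c(Br)c(OC)cc1OCOC
F8 | step 6 | racemic 8-bromo-2-[2,5-bis(methoxymethoxy)phenyl]-7-methoxy-5-(methoxymethoxy)chroman-4-one | O=C1CC(c2cc(OCOC)ccc2OCOC)Oc2c(Br)c(OC)cc(OCOC)c12
F0 | step 10 | none | none
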